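**Retrosynthetic overview**
1. The bridging γ-lactone and the Z enol acetate are made last, together, from a butenolide fused to the nine-membered ring: base-triggered transannular acyl transfer to the ring hydroxyl, then O-acetylation of the released enolate (the former butenolide ring oxygen becomes the enol acetate oxygen, so its geometry is fixed).
2. The nine-membered carbocycle and that butenolide are formed in one palladium cycle from an acyclic hydroxy 2,3-allenoate carrying a (Z)-alkenyl chloride: carbopalladation of the allene closes the carbocycle, carboxylate capture of the π-allyl closes the butenolide.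
3. The allenoate comes from an α-acetyl γ-lactone (enol triflate, elimination, saponification); the E,Z-chlorodiene comes from a terminal alkyne (carboalumination, coupling with cis-1,2-dichloroethene).
4. The α-acetyl lactone comes from (S)-citronellal, ethyl 2-bromoacetoacetate and an allenyl boronate (catalyst-controlled α-alkylation sets C11, catalyst-controlled propargylation sets C8).
5. Ring order: temporary γ-lactone (step 2, opened in step 5); nine-membered ring and butenolide together (step 5); butenolide converted to the bridging γ-lactone (step 6).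

Assumption: the antipodes of the two chiral organocatalysts in steps 1 and 2 are those expected to give the configurations drawn (the mirror-image catalysts are equally available if the sense is reversed); locants C1–C11 follow the bicyclic name of the target (C1 lactone α-carbon, C2 enol acetate carbon, C8 carbinol carbon, C11 carbon bearing the side chain).

**Step 1**
Reactants: 1 (S)-citronellal; 2 ethyl 2-bromo-3-oxobutanoate
Product: 3 ethyl 2-[(2R,3S)-3,7-dimethyl-1-oxooct-6-en-2-yl]-3-oxobutanoate
Conditions: (2R,5S)-2-tert-butyl-3,5-dimethylimidazolidin-4-one·TfOH (20 mol%), Ru(bpy)3Cl2 (0.5 mol%), 2,6-lutidine, DMF, visible light, 23 °C; used crude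
Reagents that add atoms: 2 ethyl 2-bromo-3-oxobutanoate, CCOC(=O)C(Br)C(C)=O
Why: Photoredox organocatalytic α-alkylation of an aldehyde (MacMillan type): the electrophilic 1,3-dicarbonyl radical adds to the chiral enamine on its open face, setting the aldehyde α-carbon (future C11) as R under catalyst control beside the untouched (S)-methyl centre, while the ketoester α-centre forms as a mixture that is erased in step 4.

**Step 2**
Reactants: 3 ethyl 2-[(2R,3S)-3,7-dimethyl-1-oxooct-6-en-2-yl]-3-oxobutanoate; 4 allenylboronic acid pinacol ester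
Product: 6 (4R,5S)-3-acetyl-4-[(2S)-6-methylhept-5-en-2-yl]-5-(prop-2-yn-1-yl)oxolan-2-one, via hydroxy keto ester 5 (not isolated)
Conditions: 4 (1.5 equiv), (S)-TRIP phosphoric acid (5 mol%), 4 Å MS, PhMe, −20 °C; then K2CO3, EtOH, 23 °C
Reagents that add atoms: 4 allenylboronic acid pinacol ester, C=C=CB1OC(C)(C)C(C)(C)O1
Why: Chiral-phosphoric-acid-catalysed propargylation with an allenylboronate (closed six-membered SE2′ transition state, aldehyde chosen over ketone) sets the carbinol carbon (future C8) as S under catalyst control, and under mild base the new alkoxide closes onto the ethyl ester (lactonisation, as in the acetoacetate/epoxide route to α-acetyl butyrolactones) to give the 4,5-trans lactone.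

**Step 3**
Reactants: 6 (4R,5S)-3-acetyl-4-[(2S)-6-methylhept-5-en-2-yl]-5-(prop-2-yn-1-yl)oxolan-2-one; 7 trimethylaluminium; 8 (Z)-1,2-dichloroethene
Product: 10 (4R,5S)-3-acetyl-5-[(2E,4Z)-5-chloro-2-methylpenta-2,4-dien-1-yl]-4-[(2S)-6-methylhept-5-en-2-yl]oxolan-2-one, via alkenylalane 9 (not isolated)
Conditions: 7 (4 equiv), Cp2ZrCl2 (0.5 equiv), H2O (1 equiv), CH2Cl2, −23 °C; then 8 (10 equiv), ZnCl2, Pd(PPh3)4 (5 mol%), THF, 23 to 45 °C
Reagents that add atoms: 7 trimethylaluminium, C[Al](C)C; 8 (Z)-1,2-dichloroethene, Cl/C=C\Cl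
Why: Negishi zirconium-catalysed syn-carboalumination puts methyl on the internal and aluminium on the terminal alkyne carbon (E-trisubstituted alkene), and Negishi-type palladium coupling of the alkenylalane with cis-1,2-dichloroethene proceeds with retention on both partners to give the (2E,4Z)-chlorodiene, the keto lactone being masked in situ as its aluminium enolate.

**Step 4**
Reactants: 10 (4R,5S)-3-acetyl-5-[(2E,4Z)-5-chloro-2-methylpenta-2,4-dien-1-yl]-4-[(2S)-6-methylhept-5-en-2-yl]oxolan-2-one
Product: 12 (4R,5S)-5-[(2E,4Z)-5-chloro-2-methylpenta-2,4-dien-1-yl]-3-ethenylidene-4-[(2S)-6-methylhept-5-en-2-yl]oxolan-2-one, via enol triflate 11 (not isolated)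
Conditions: Tf2O, Et3N, CH2Cl2, −78 °C; then LiN(SiMe3)2 (1.1 equiv), THF, −78 °C
Reagents that add atoms: none
Why: O-triflation of the β-keto lactone enol, then γ-deprotonation of the methyl group and E1cB loss of triflate (vinyl triflate to allenoate elimination) gives the α-vinylidene lactone; the stereochemically undefined C3 becomes an allene carbon and C4/C5 are not touched.

**Step 5**
Reactants: 12 (4R,5S)-5-[(2E,4Z)-5-chloro-2-methylpenta-2,4-dien-1-yl]-3-ethenylidene-4-[(2S)-6-methylhept-5-en-2-yl]oxolan-2-one; 13 lithium hydroxide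
Product: 15 (4Z,6E,9S,10R)-9-hydroxy-7-methyl-10-[(2S)-6-methylhept-5-en-2-yl]-3,8,9,10-tetrahydro-1H-cyclonona[c]furan-1-one, via lithium allenoate 14 (not isolated)
Conditions: 13 (1.0 equiv), THF/H2O, 0 °C; evaporate, PhMe azeotrope; then Pd2(dba)3 (5 mol%), XPhos (12 mol%), DMF, 70 °C, slow addition to 2 mM
Reagents that add atoms: 13 lithium hydroxide, [Li+].[OH-]
Why: Proposed new method: after saponification, zerovalent palladium inserts into the Z-alkenyl chloride with retention, intramolecular carbopalladation of the allene at its central carbon closes the nine-membered ring, and the resulting π-allylpalladium is captured at its CH2 end by the neighbouring carboxylate to close the butenolide, so both rings form in one catalytic cycle with no new stereocentre; the closest known reactions are the Ma coupling–cyclisation of 2,3-allenoic acids with alkenyl halides and the Ma–Negishi cyclic carbopalladation of ω-haloallenes to medium rings, and no base remains afterwards to isomerise the product.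

**Step 6**
Reactants: 15 (4Z,6E,9S,10R)-9-hydroxy-7-methyl-10-[(2S)-6-methylhept-5-en-2-yl]-3,8,9,10-tetrahydro-1H-cyclonona[c]furan-1-one; 16 acetic anhydride
Product: 19 (Z)-[(1S,3Z,5E,8S,11R)-6-methyl-11-[(2S)-6-methylhept-5-en-2-yl]-10-oxo-9-oxabicyclo[6.2.1]undeca-3,5-dien-2-ylidene]methyl acetate, via potassium furanolate 17 (not isolated), via potassium trienolate 18 (not isolated)
Conditions: KN(SiMe3)2 (1.1 equiv), THF, −78 to 23 °C; then 16 (3 equiv), −78 to 0 °C
Reagents that add atoms: 16 acetic anhydride, CC(=O)OC(C)=O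
Why: Proposed new method: γ-deprotonation gives the 2-oxidofuran 17, reversible proton transfer to its C3 exposes the enol-lactone tautomer, and the C9 alkoxide takes over the acyl group transannularly (only the cis-bridged epimer can close, which sets C1 as S) to release the aldehyde trienolate 18 with its oxygen still cis to C1 as in the furan ring, so O-acetylation gives the Z enol acetate; the closest known reactions are acyl transfer from enol lactones to alkoxides and O-acylation of preformed potassium enolates with retention of geometry, and the net change (allylic ester to saturated lactone plus conjugated enolate) is strongly downhill.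

**Compound list**
1 | (S)-citronellal, (3S)-3,7-dimethyloct-6-enal | O=CC[C@@H](C)CCC=C(C)C | starting material
2 | ethyl 2-bromo-3-oxobutanoate | CCOC(=O)C(Br)C(C)=O | starting material
3 | ethyl 2-[(2R,3S)-3,7-dimethyl-1-oxooct-6-en-2-yl]-3-oxobutanoate (epimers at the ketoester carbon) | CCOC(=O)C(C(C)=O)[C@H](C=O)[C@@H](C)CCC=C(C)C | intermediate
4 | allenylboronic acid pinacol ester, 4,4,5,5-tetramethyl-2-(propa-1,2-dien-1-yl)-1,3,2-dioxaborolane | C=C=CB1OC(C)(C)C(C)(C)O1 | starting material
5 | ethyl (3R,4S)-2-acetyl-4-hydroxy-3-[(2S)-6-methylhept-5-en-2-yl]hept-6-ynoate (C2 epimers) | CCOC(=O)C(C(C)=O)[C@H]([C@@H](O)CC#C)[C@@H](C)CCC=C(C)C | intermediate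
6 | (4R,5S)-3-acetyl-4-[(2S)-6-methylhept-5-en-2-yl]-5-(prop-2-yn-1-yl)oxolan-2-one (C3 epimers/enol; 4,5-trans) | C#CC[C@@H]1OC(=O)C(C(C)=O)[C@H]1[C@@H](C)CCC=C(C)C | intermediate
7 | trimethylaluminium | C[Al](C)C | starting material
8 | (Z)-1,2-dichloroethene | Cl/C=C\Cl | starting material
9 | (4R,5S)-3-acetyl-5-[(2E)-3-(dimethylalumanyl)-2-methylprop-2-en-1-yl]-4-[(2S)-6-methylhept-5-en-2-yl]oxolan-2-one | C[Al](C)/C=C(\C)C[C@@H]1OC(=O)C(C(C)=O)[C@H]1[C@@H](C)CCC=C(C)C | intermediate
10 | (4R,5S)-3-acetyl-5-[(2E,4Z)-5-chloro-2-methylpenta-2,4-dien-1-yl]-4-[(2S)-6-methylhept-5-en-2-yl]oxolan-2-one | Cl/C=C\C=C(/C)C[C@@H]1OC(=O)C(C(C)=O)[C@H]1[C@@H](C)CCC=C(C)C | intermediate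
11 | 1-[(4R,5S)-5-[(2E,4Z)-5-chloro-2-methylpenta-2,4-dien-1-yl]-4-[(2S)-6-methylhept-5-en-2-yl]-2-oxooxolan-3-ylidene]ethyl trifluoromethanesulfonate (E/Z mixture) | Cl/C=C\C=C(/C)C[C@@H]1OC(=O)C(=C(C)OS(=O)(=O)C(F)(F)F)[C@H]1[C@@H](C)CCC=C(C)C | intermediate
12 | (4R,5S)-5-[(2E,4Z)-5-chloro-2-methylpenta-2,4-dien-1-yl]-3-ethenylidene-4-[(2S)-6-methylhept-5-en-2-yl]oxolan-2-one | Cl/C=C\C=C(/C)C[C@@H]1OC(=O)C(=C=C)[C@H]1[C@@H](C)CCC=C(C)C | intermediate
13 | lithium hydroxide | [Li+].[OH-] | starting material
14 | lithium (3R,4S,6E,8Z)-9-chloro-2-ethenylidene-4-hydroxy-6-methyl-3-[(2S)-6-methylhept-5-en-2-yl]nona-6,8-dienoate | [Li+].[O-]C(=O)C(=C=C)[C@H]([C@@H](O)C/C(C)=C/C=C\Cl)[C@@H](C)CCC=C(C)C | intermediate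
15 | (4Z,6E,9S,10R)-9-hydroxy-7-methyl-10-[(2S)-6-methylhept-5-en-2-yl]-3,8,9,10-tetrahydro-1H-cyclonona[c]furan-1-one (butenolide fused through its C=C to the nine-membered ring) | O=C1OCC(/C=C\C=C(/C)C[C@@H]2O)=C1[C@H]2[C@@H](C)CCC=C(C)C | intermediate
16 | acetic anhydride | CC(=O)OC(C)=O | starting material
17 | potassium (4Z,6E,9S,10R)-9-hydroxy-7-methyl-10-[(2S)-6-methylhept-5-en-2-yl]-9,10-dihydro-8H-cyclonona[c]furan-1-olate | [K+].[O-]C1=C2C(/C=C\C=C(/C)C[C@H](O)[C@@H]2[C@@H](C)CCC=C(C)C)=CO1 | intermediate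
18 | potassium (Z)-[(1S,3Z,5E,8S,11R)-6-methyl-11-[(2S)-6-methylhept-5-en-2-yl]-10-oxo-9-oxabicyclo[6.2.1]undeca-3,5-dien-2-ylidene]methanolate | [K+].[O-]/C=C1/C=C\C=C(/C)C[C@@H]2OC(=O)[C@H]1[C@H]2[C@@H](C)CCC=C(C)C | intermediate
19 | (Z)-[(1S,3Z,5E,8S,11R)-6-methyl-11-[(2S)-6-methylhept-5-en-2-yl]-10-oxo-9-oxabicyclo[6.2.1]undeca-3,5-dien-2-ylidene]methyl acetate (CNP0287742.1) | CC(=O)O/C=C1/C=C\C=C(/C)C[C@@H]2OC(=O)[C@H]1[C@H]2[C@@H](C)CCC=C(C)C | target

**Totals**
Total step count: 6. Longest linear sequence: 6 (from 1).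

**Steps most likely to fail, and fallbacks**

Step 5 (nine-membered ring closure by carbopalladation may lose to oligomerisation, or the allenoate may cyclise without coupling). The fallback sets out from 14 and comes back at 15, and separates the two ring closures. Lithium allenoate 14 is iodolactonised (I2, MeCN/H2O, a known reaction of 2,3-allenoic acids) to the iodobutenolide 3-[(1R,2S,4E,6Z)-7-chloro-2-hydroxy-4-methyl-1-[(2S)-6-methylhept-5-en-2-yl]hepta-4,6-dien-1-yl]-4-iodofuran-2(5H)-one F1. Iodine–tin exchange (Me3SnSnMe3, Pd(PPh3)4) gives the stannyl butenolide F2 (same structure with SnMe3 in place of iodine). An intramolecular Stille coupling of the alkenyl stannane onto the Z-alkenyl chloride (Pd2(dba)3, P(t-Bu)3, CsF, dioxane, high dilution) then closes the carbocycle and gives 15.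

Step 6 (the acyl transfer may be slow, or the trienolate may be protonated or C-acylated before it is trapped). The fallback sets out from 15 and comes back at 19, and separates isomerisation from acetylation. 15 is equilibrated with catalytic KOt-Bu in THF/t-BuOH, which gives the thermodynamic formyl lactone (1S,3Z,5E,8S,11R)-6-methyl-11-[(2S)-6-methylhept-5-en-2-yl]-10-oxo-9-oxabicyclo[6.2.1]undeca-3,5-diene-2-carbaldehyde F3 as C2 epimers. F3 is then converted to the enol acetate (KN(SiMe3)2 at −78 °C then Ac2O, or Ac2O/KOAc). The enol acetate geometry is no longer set by the ring, so the Z isomer 19 is separated from its E isomer by chromatography.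

Step 1 (bromine transfer to the enamine, furan formation from the 1,4-ketoaldehyde, or poor control next to the existing stereocentre). The fallback sets out from 1 and comes back at 6, and brings in the acetyl group later by Claisen chemistry. 1 is α-cyanomethylated with bromoacetonitrile under the same photoredox/imidazolidinone conditions to the cyano aldehyde (3S,4S)-3-formyl-4,8-dimethylnon-7-enenitrile F4. Propargylation as in step 2 gives the hydroxy nitrile (3S,4S)-4-hydroxy-3-[(2S)-6-methylhept-5-en-2-yl]hept-6-ynenitrile F5. Alkaline hydrolysis and acidification give the lactone (4S,5S)-4-[(2S)-6-methylhept-5-en-2-yl]-5-(prop-2-yn-1-yl)oxolan-2-one F6. Its lithium enolate (LiN(SiMe3)2, 2 equiv, THF, −78 °C) is acetylated with N-acetylimidazole to give 6.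

**Further compounds**
F1 | step 5 | 3-[(1R,2S,4E,6Z)-7-chloro-2-hydroxy-4-methyl-1-[(2S)-6-methylhept-5-en-2-yl]hepta-4,6-dien-1-yl]-4-iodofuran-2(5H)-one | O=C1OCC(I)=C1[C@H]([C@@H](O)C/C(C)=C/C=C\Cl)[C@@H](C)CCC=C(C)C
F2 | step 5 | 3-[(1R,2S,4E,6Z)-7-chloro-2-hydroxy-4-methyl-1-[(2S)-6-methylhept-5-en-2-yl]hepta-4,6-dien-1-yl]-4-(trimethylstannyl)furan-2(5H)-one | O=C1OCC([Sn](C)(C)C)=C1[C@H]([C@@H](O)C/C(C)=C/C=C\Cl)[C@@H](C)CCC=C(C)C
F3 | step 6 | (1S,3Z,5E,8S,11R)-6-methyl-11-[(2S)-6-methylhept-5-en-2-yl]-10-oxo-9-oxabicyclo[6.2.1]undeca-3,5-diene-2-carbaldehyde (C2 epimers) | O=CC1/C=C\C=C(/C)C[C@@H]2OC(=O)[C@H]1[C@H]2[C@@H](C)CCC=C(C)C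
F4 | step 1 | (3S,4S)-3-formyl-4,8-dimethylnon-7-enenitrile | N#CC[C@H](C=O)[C@@H](C)CCC=C(C)C
F5 | step 1 | (3S,4S)-4-hydroxy-3-[(2S)-6-methylhept-5-en-2-yl]hept-6-ynenitrile | N#CC[C@H]([C@@H](O)CC#C)[C@@H](C)CCC=C(C)C
F6 | step 1 | (4S,5S)-4-[(2S)-6-methylhept-5-en-2-yl]-5-(prop-2-yn-1-yl)oxolan-2-one | C#CC[C@@H]1OC(=O)C[C@H]1[C@@H](C)CCC=C(C)C
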